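At early times free catalyst meets two substrates at once, and reagent is consumed by whichever catalyst intermediate it encounters.

| flask | starting material | second substrate | reagent | free catalyst | temperature | time | remark |
|---|---|---|---|---|---|---|---|
| Sunday's | 2.0 mM | 4.00 mM | 3.00 mM | 0.30 mM | 85 °C | 15 s |  |
| Thursday's | 2.0 mM | 4.00 mM | 3.00 mM | 0.30 mM | 100 °C | 15 s |  |
| Wednesday's | 2.0 mM | 4.00 mM | 3.00 mM | 0.30 mM |  | 15 s | at 100 °C until 3.0 s, from then on at 70 °C |
| Saturday's | 2.0 mM | 4.00 mM | 3.00 mM | 0.30 mM | 70 °C | 15 s |  |

- which flask leads in amount of target, in percent of the starting material charged ("all alike" within 1.5 percentage points) (Sunday's / Thursday's / Wednesday's / Saturday's / all alike)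
- how much target is there at the end, in percent of the starting material charged: Sunday's
- how much target is there at the end, in percent of the starting material charged: Thursday's
- how much target is there at the end, in percent of the starting material charged: Wednesday's
- how much target is there at the end, in percent of the starting material charged: Saturday's

- the constants hold at 100 °C; other temperatures follow from the activation energies and enthalpies

    reagent + catalyst intermediate B → free catalyst + second product (k1 = 7950 M⁻¹ s⁻¹, Ea1 = 16.0 kJ mol⁻¹)
    second substrate + free catalyst ⇌ catalyst intermediate B (K2 = 330 M⁻¹, k2 = 1320 M⁻¹ s⁻¹, Ea2 = 55.0 kJ mol⁻¹, ΔH2 = −53.0 kJ mol⁻¹)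
    reagent + catalyst intermediate A → free catalyst + target (k3 = 530 M⁻¹ s⁻¹, Ea3 = 35.0 kJ mol⁻¹)
    starting material ⇌ dormant form (K4 = 8.83, k4 = 0.382 s⁻¹, Ea4 = 85.0 kJ mol⁻¹, ΔH4 = 9.00 kJ mol⁻¹)
    starting material + free catalyst ⇌ catalyst intermediate A (K5 = 1310 M⁻¹, k5 = 9820 M⁻¹ s⁻¹, Ea5 = 15.0 kJ mol⁻¹, ΔH5 = 10.0 kJ mol⁻¹)
    catalyst intermediate A → spent catalyst (k6 = 0.191 s⁻¹, Ea6 = 102 kJ mol⁻¹)
    (constants at 100 °C)

A ledger of the reagent can be drawn up for Wednesday's flask. The limiting reagent is the reagent, because its 3.00 mM stands against 6.00 mM of the two substrates together. A mole of it has three possible entries: spent on catalyst intermediate A, which makes target; spent on catalyst intermediate B, which makes second product; or unused. The rate of the first entry over that of the second is the constant 530 M⁻¹ s⁻¹ times c(catalyst intermediate A), over 7950 M⁻¹ s⁻¹ times c(catalyst intermediate B), so c(reagent) cancels, but the ratio of the two intermediates stays in it, and that ratio can change with time.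

Suppose next that each intermediate stands in equilibrium with free catalyst, with constants 1310 M⁻¹ and 330 M⁻¹. Then c(free catalyst) cancels as well, and the ratio depends on c(starting material) over c(second substrate), taken here at their charges of 2.0 mM and 4.00 mM, so that time drops out of the estimate, although both concentrations change in Wednesday's flask. This gives 0.117 for the fraction of spent reagent that leaves as target, the target share, a form of selectivity factor. It uses the constants at 100 °C, Wednesday's opening temperature, and the later stretch at 70 °C is not reckoned.

The assumption is fair for catalyst intermediate A, whose return to free catalyst at 7.50 s⁻¹ is faster than its onward step at 1.59 s⁻¹. It is weaker for catalyst intermediate B, whose onward step at the full charge of reagent, at 23.9 s⁻¹, is faster than its return to free catalyst at 4.00 s⁻¹. The two rates match at c(reagent) = 0.503 mM, so the target share is strictly a figure for thin reagent. Closing the books with the whole charge spent puts 0.351 mM into target and 2.65 mM into second product. The reckoning therefore gives Wednesday's 17.5 % of target.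

The forecast, which is higher than this reckoning for Wednesday's, names Saturday's as the leader, with Sunday's 36 %, Thursday's 33 %, Wednesday's 35 % and Saturday's 40 %, on the ground that “the second substrate's fast catalytic loop burns most of the reagent within seconds”.

The simulation puts Saturday's in the lead, with Saturday's 35.1 %, Sunday's 31.1 %, Thursday's 25.4 % and Wednesday's 25.6 %.

Wednesday's books at 15.0 s show 0.512 mM of target, 2.25 mM of second product and 0.241 mM of reagent unused, a target share of 0.185 against the reckoned 0.117. At 2.71 s in Wednesday's flask, catalyst intermediate B falls back at 0.34 times the rate at which it goes on, so the equilibrium assumed for it does not stand at that time. A neighbour of Wednesday's charged with 0.75 mM of reagent gets 4.39 % of target from the same share. Its simulation ends with 0 % of the reagent left and 4.27 % of target.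

Its constants were chosen freely.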